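The cyclohexanone ring (C1 = carbonyl carbon, C4 = carbinol carbon) is cut at C2–C3 and C4–C5. Methyl vinyl ketone supplies C1, C2, C5 and C6; an α-oxygenated aldehyde supplies C3 (formyl carbon) and C4 (α-carbon) together with the tertiary oxygen and the two-carbon side chain. A Robinson annulation joins them in one operation: Michael addition makes C4–C5 and creates the fully substituted oxygenated carbon, aldol condensation makes C2–C3 and closes the ring. The step exploits the 1,4-relationship between ring ketone and carbinol carbon. The precursor, 2-phenyl-1,3-dioxane-4-carbaldehyde, comes from the benzylidene acetal of butane-1,2,4-triol; one hydrogenation later saturates the enone and unmasks both hydroxyls for selective palmitoylation.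

Key step: step 3

Remark: the target has no stereocentre, so racemic butane-1,2,4-triol is used; intermediates 2, 3 and 8 are racemates (one enantiomer drawn for 2 and 3), and 5, 6 and 7 are diastereomer mixtures written without descriptors, because every stereocentre is gone after step 4.

Step 1
Reactants: 1 butane-1,2,4-triol (racemic)
Product: 2 cis-(2-phenyl-1,3-dioxan-4-yl)methanol (racemic, 2R*,4R*; phenyl and hydroxymethyl both equatorial)
Conditions: PhCH(OMe)2 (1.1 equiv), camphorsulfonic acid (cat.), CH2Cl2, rt
Reagents that add atoms: benzaldehyde dimethyl acetal, COC(OC)c1ccccc1
Why: Acid-catalysed transacetalisation under thermodynamic control should favour the six-membered 1,3-dioxane across the 2- and 4-oxygens, with both substituents equatorial (cis), over the five-membered dioxolane, as is usual for benzylidene acetals of 1,2,4-triols.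

Step 2
Reactants: 2 cis-(2-phenyl-1,3-dioxan-4-yl)methanol
Product: 3 cis-2-phenyl-1,3-dioxane-4-carbaldehyde (racemic, 2R*,4R*)
Conditions: TEMPO (10 mol%), PhI(OAc)2 (1.1 equiv), CH2Cl2, rt; used crude
Reagents that add atoms: none
Why: Oxoammonium (TEMPO) oxidation with PhI(OAc)2 as terminal oxidant should stop at the aldehyde under anhydrous conditions and tolerate the acetal; epimerisation at the α-carbon is harmless because that centre is planarised in step 3.

Step 3
Reactants: 3 cis-2-phenyl-1,3-dioxane-4-carbaldehyde; 4 methyl vinyl ketone (but-3-en-2-one)
Product: 7 2-phenyl-1,3-dioxaspiro[5.5]undec-7-en-9-one, via Michael adduct keto aldehyde 5 (not isolated), via aldol ketol 6 (not isolated)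
Conditions: pyrrolidine (30 mol%), AcOH (30 mol%), toluene, 0 °C to rt, then 60 °C
Reagents that add atoms: none
Why: Pyrrolidinium acetate converts aldehyde 3 into its enamine, whose oxygen-bearing α-carbon (dioxane C4, the future carbinol carbon) adds to the β-carbon of 4 (Michael addition, first C–C bond) to give keto aldehyde 5; the methyl ketone of 5, again as its enamine, attacks the formyl carbon (aldol addition, second C–C bond) to give ketol 6, which dehydrates to the conjugated enone 7. This is a Robinson annulation, and the closest known case is the annulation of α-branched aldehydes with methyl vinyl ketone to 4,4-disubstituted cyclohex-2-enones. The cyclohexenone ring closes in a 6-(enolendo)-exo-trig aldol mode. The spiro stereocentre forms without control relative to the acetal carbon, which is harmless because the spiro carbon stops being a stereocentre once the ring is saturated and the acetal carbon is removed in step 4; the carbinol centre of 6 is erased by dehydration. The step needs the aldehyde to act as the first donor and the ring to close through the methyl group: 3 has a single α-hydrogen, 5 has no aldehyde α-hydrogen left, and attack by the ketone CH2 would give a four-membered ring, so only the six-membered closure is open. The buffered, near-neutral medium should spare the benzylidene acetal and the γ-alkoxy enone, which would aromatise with loss of the tertiary oxygen under strong acid.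

Step 4
Reactants: 7 2-phenyl-1,3-dioxaspiro[5.5]undec-7-en-9-one
Product: 9 4-hydroxy-4-(2-hydroxyethyl)cyclohexan-1-one, via saturated spiro acetal ketone 8 (not isolated)
Conditions: H2 (1 atm), Pd/C, EtOAc/EtOH, rt
Reagents that add atoms: none
Why: Heterogeneous hydrogenation should saturate the enone C=C first (giving 8) and then cleave both benzylic C–O bonds of the benzylidene acetal by hydrogenolysis, freeing the tertiary and the primary hydroxyl while the ketone stays untouched on Pd under neutral conditions; no stereocentre remains.

Step 5
Reactants: 9 4-hydroxy-4-(2-hydroxyethyl)cyclohexan-1-one; 10 palmitoyl chloride (hexadecanoyl chloride)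
Product: 11 2-(1-hydroxy-4-oxocyclohexyl)ethyl hexadecanoate (target)
Conditions: pyridine (1.5 equiv), CH2Cl2, 0 °C
Reagents that add atoms: none
Why: O-Acylation with an acid chloride and pyridine at low temperature should be chemoselective for the unhindered primary hydroxyl over the tertiary ring hydroxyl, giving the target ester directly.

Compound list
1 | butane-1,2,4-triol (racemic) | OCC(O)CCO | starting material
2 | cis-(2-phenyl-1,3-dioxan-4-yl)methanol (racemic, 2R*,4R*) | OC[C@H]1CCO[C@@H](c2ccccc2)O1 | intermediate
3 | cis-2-phenyl-1,3-dioxane-4-carbaldehyde (racemic, 2R*,4R*) | O=C[C@H]1CCO[C@@H](c2ccccc2)O1 | intermediate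
4 | methyl vinyl ketone (but-3-en-2-one) | CC(=O)C=C | starting material
5 | 4-(3-oxobutyl)-2-phenyl-1,3-dioxane-4-carbaldehyde (diastereomer mixture) | CC(=O)CCC1(C=O)CCOC(c2ccccc2)O1 | intermediate (not isolated)
6 | 7-hydroxy-2-phenyl-1,3-dioxaspiro[5.5]undecan-9-one (diastereomer mixture) | O=C1CC(O)C2(CC1)CCOC(c1ccccc1)O2 | intermediate (not isolated)
7 | 2-phenyl-1,3-dioxaspiro[5.5]undec-7-en-9-one (diastereomer mixture) | O=C1C=CC2(CC1)CCOC(c1ccccc1)O2 | intermediate
8 | 2-phenyl-1,3-dioxaspiro[5.5]undecan-9-one (racemic) | O=C1CCC2(CC1)CCOC(c1ccccc1)O2 | intermediate (not isolated)
9 | 4-hydroxy-4-(2-hydroxyethyl)cyclohexan-1-one | O=C1CCC(O)(CCO)CC1 | intermediate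
10 | palmitoyl chloride (hexadecanoyl chloride) | CCCCCCCCCCCCCCCC(=O)Cl | starting material
11 | 2-(1-hydroxy-4-oxocyclohexyl)ethyl hexadecanoate | CCCCCCCCCCCCCCCC(=O)OCCC1(O)CCC(=O)CC1 | target

Total step count: 5. Longest linear sequence: 5 steps (1 → 2 → 3 → 7 → 9 → 11).

Steps most likely to fail

Step 3. The hindered α-alkoxy aldehyde may form its enamine too slowly under catalytic conditions, so that methyl vinyl ketone polymerises or the sequence stalls before ring closure. If the medium turns too acidic or too hot, the γ-alkoxy enone may also lose the tertiary oxygen by aromatisation. The fallback sets out from 3 and returns at 7; it activates the donor stoichiometrically and separates the two bond formations. Aldehyde 3 is condensed with pyrrolidine (K2CO3, toluene, rt) to the enamine 1-[(2-phenyl-1,3-dioxan-4-ylidene)methyl]pyrrolidine F1. F1 is treated with 4 (MeCN, rt) and should give the spirocyclic 2-(pyrrolidin-1-yl)-3,4-dihydro-2H-pyran aminal F2. Buffered hydrolysis (AcOH/NaOAc, H2O, rt) should release keto aldehyde 5, which is isolated this time. Ring closure of 5 with KOH in MeOH at rt should then pass through ketol 6 to enone 7.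

Step 4. Hydrogenolysis of the allylic C–O bond at the spiro carbon may compete with saturation of the alkene, or the acetal cleavage may stall. The fallback sets out from 7 and returns at 9; it replaces the single hydrogenation by two non-hydrogenolytic operations. Conjugate reduction of 7 with [(Ph3P)CuH]6 (wet toluene, rt) should give the saturated acetal 8, now isolated, and 80% aqueous AcOH at 40 °C should hydrolyse the benzylidene acetal to 9 with release of benzaldehyde. No compound outside the list is made (F0).

Step 5. Acylation may spill over to the tertiary hydroxyl or give a diester, and the primary hydroxyl may react sluggishly if 9 sits partly as a transannular hemiketal. The fallback sets out from 9 and returns at 11; it uses biocatalytic transesterification in place of an acid chloride. Immobilised Candida antarctica lipase B with vinyl palmitate (MTBE, 40 °C) should accept only the primary hydroxyl. No compound outside the list is made (F0).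

Further compounds
F1 | step 3 | 1-[(2-phenyl-1,3-dioxan-4-ylidene)methyl]pyrrolidine (E/Z mixture) | C1CCN(C1)C=C1CCOC(c2ccccc2)O1
F2 | step 3 | spirocyclic aminal: 6-methyl-2-(pyrrolidin-1-yl)-3,4-dihydro-2H-pyran whose C3 is C4 of the 2-phenyl-1,3-dioxane (diastereomer mixture) | CC1=CCC2(CCOC(c3ccccc3)O2)C(N2CCCC2)O1
F0 | step 4 | none | none
F0 | step 5 | none | none
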